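**Numbering.** Atom numbers are kaurane-type: ring A is C1(=O), C2=C3, C4(CH3)2, C5 (bearing C6H2OH) and C10; the lactone is C10–C20H2–O–C7(=O)–C8–C9; ring C is C8, C9, C11, C12, C13, C14; ring D is C8, C15(=O), C16(OH)(C17H3), C13, C14. Compound numbers 1–25 are those of the steps and of the list after them; 25 is the target.

## Analysis of the target

Compound 25 is a 6,7-seco-kauranoid. Ring A, a 4,4-dimethylcyclohex-2-enone, is joined through the spiro carbon C10 to a δ-lactone, and the lactone is fused along C8–C9 to a bicyclo[3.2.1]octane made of ring C and ring D. There are six stereocentres: C5, C10 (quaternary), C9, C8 (quaternary), C13 and the tertiary carbinol C16. On ring A the C6 arm and the C20 arm are cis. About C9–C10, C11 lies next to C1 and anti to C5. H9 and C15 are cis on the lactone ring, so C10 is axial on the chair of ring C and anti to the C8–C15 bond. C13 follows from the bridge, and at C16 the hydroxyl is exo (toward the C14 bridge) and the methyl endo (toward C11–C12). The sensitive groups are the non-enolisable ring A enone, a lactone whose α-carbon C8 is quaternary and also α to the C15 ketone (open to retro-Claisen cleavage), a tertiary α-ketol at C15/C16 (acyloin shift), a latent retro-aldol relation between C1 and C20, and a free primary alcohol. The difficulty lies in the two quaternary carbons that flank C9, in closing the bridged ring D, and in reaching the oxidation pattern without confusing enolisable positions. The strategy rests on C5 and C10: adjacent ring A carbons with cis one-carbon oxygenated arms (C6, C20), C10 being quaternary and α to the C1 ketone. That is the footprint of a cyclobutene fused across C10=C5 of a cyclohexenone and then cut at C6=C20.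

## Retrosynthetic reasoning

25 comes from its C6 silyl ether 24. The last skeletal heteroatom bond cut is C16–O, which leads back to the 16-methyl ketone 23: C16 is the only enolisable carbon, and the exo face of the C15=C16 enolate is the open one, so oxidation there should give the required hydroxyl orientation.

23 is cut at C16–C17 to ketone 22. Methylation of the same enolate is unambiguous, and its stereochemical outcome does not matter because C16 is planarised again.

22 is traced through bromide 21 to cyclopropyl ketone 20 by reconnecting C12 to C16. This turns the bridged ring D into the product of a carbene addition to a ring C alkene. The forward steps must then break C16–C12 and not C16–C13, which orbital overlap with the C15 carbonyl should ensure, and they must do so without a reducing metal so that the ring A enone survives.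

20 is cut at C16–C13 and C16–C12 to diazoketone 19, and 19 goes back to the acetyl compound 17 by diazo transfer onto the acetyl methyl group (C16). The tether fixes C13.

17 is cut at C9–C11 and C8–C14 into dienophile 15 and diene 16. A Diels–Alder reaction sets C9 and C8 together, cis by suprafaciality; the face is chosen by the spiro centre C10, whose flat C1 carbonyl side is more open than its C5 side.

15 goes back to the acetyl lactone 12 (C8=C9 by selenoxide elimination) and 12 to lactone 11 (C8–C15 by acylation of the lactone enolate). The acetyl group supplies C15 and C16 and gives the second activating group for the cycloaddition.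

11 comes from the saturated ketone 10 by C2–C3 dehydrogenation, and 10 from alcohol 9 by silylation. The enone is installed this early on purpose: it is already the ring A of 25, it removes the only competing acidic position, and it keeps C1 trigonal for the cycloaddition.

9 is opened at the lactone C–O bond to diol ester 8, and 8 is reconnected at C6=C20 to cyclobutene 6. Oxidative cleavage and reduction give both arms at the alcohol level, and only the C20 hydroxyl can reach C7 through a six-membered ring.

6 is cut at C10–C20 and C5–C6 into enone 4 and 5. This is the key disconnection: it creates the quaternary C10 and the cis relation of the two arms in one step from an achiral enone.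

4 is cut at the C10–C9 bond into iodide 2 and zinc reagent 3, and 2 comes from the commercial enone 1.

## Alternatives that were turned down

Alternative 1: The spiro centre is made by cutting C9–C10 and the lactone C–O bond. A low-valent titanocene reagent (trivalent titanium) opens a ring A spiro-epoxide at C10–C20 by single-electron transfer, the tertiary C10 radical adds to an acrylate ester, and the C20 alkoxide closes onto the new ester to give the bis-silylated spirolactone A1.
- For it: the quaternary carbon and the lactone arise in one operation by a radical addition that tolerates the crowding at C10. The reaction type has close precedent for spirolactones. The acceptor should enter anti to the C5 arm, which is the relative configuration needed.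
- Against it for 25: the epoxide must already carry C5 in enantiopure form and an oxygen at C1, so an asymmetric synthesis of a trisubstituted ring A precedes the key step. A1 holds C1 as a protected carbinol, which adds a stereocentre to erase, extra redox and protecting-group steps, and a tetrahedral C1 at the stage where ring C is attached. It also ends at the same stage as 10, with rings C and D still to build.
- Comparison: on precedent for the quaternary centre this alternative is stronger than the photochemical step. The chosen route offers instead a three-step access to 6, with C1 already a ketone and both oxygenated arms delivered at once.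

Alternative 2: Ring A is disconnected at C5–C10. The silyl ketene acetal of a δ-lactone bearing a trisubstituted alkenyl group at its carbinol carbon undergoes an Ireland–Claisen ring contraction; C5–C10 forms as the temporary O–C2 bond breaks, giving cyclohexene acid A2.
- For it: a thermal, scalable [3,3] shift through a constrained array. The relative configuration of the adjacent tertiary and quaternary centres follows from alkene geometry, and the absolute configuration is relayed from one carbinol centre. On predictability of relative stereochemistry and on scale it is at least equal to a photoreaction.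
- Against it for 25: the precursor needs a geometrically pure trisubstituted alkene with two differentiated oxygenated chains. A2 carries C6 as an acid, C7 as a silyl ether and C20 as a benzyl-type ether, so several oxidation-state corrections and deprotections precede lactonisation. Ring A emerges with a C1=C2 alkene and no oxygen at C1, so the enone needs an oxidative transposition next to a quaternary carbon.
- Comparison: the chosen disconnection gives C6, C7 and C20 at the right oxidation level after one ozonolysis, and the C1 ketone is the chromophore of the key step.

Alternative 3: The bicyclo[3.2.1]octane and the lactone are made together. An oxyallyl cation from a chloromethyl ketone (C9–C11–C12) is tethered through the C20 ester to a cyclopentadiene that contains ring D; an intramolecular (4+3) cycloaddition across C8 and C13 forms C8–C9 and C12–C13 and gives A3.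
- For it: no other plan forms as many skeletal bonds and rings in one step. C8, C9 and C13 are set together, and the C15=C16 alkene of A3 is well placed for a short conversion into the ketol. In convergency it is clearly ahead of the chosen route, which needs eight steps for rings C and D.
- Against it: substituted cyclopentadienes equilibrate by 1,5-hydrogen shifts, so only part of the diene is the productive isomer. The C8–C9 bond joins a carbon next to the quaternary C10 to a fully substituted diene terminus. The ester tether prefers the extended conformation, and the facial sense relative to C10 rests on that flexible tether. A3 also carries a C11 ketone to delete and a ring A alkene without oxygen at C1.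
- Comparison: the chosen route spends more steps but spreads the risk over separate reactions (cycloaddition, carbene addition, ring opening), each with its own stereochemical logic.

Key step: step 3

Assumption: the antipode of the oxazaborolidine that exposes the enone face leading to 6 is used; the steps are written for the (S)-prolinol-derived catalyst, and the mirror-image catalyst is substituted if the sense of induction is the opposite.

## Steps

Step 1
Reactants: 1 (4,4-dimethylcyclohex-2-en-1-one)
Product: 2 2-iodo-4,4-dimethylcyclohex-2-en-1-one
Conditions: I2 (1.5 equiv), pyridine/CH2Cl2, 0 → 25 °C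
Reagents that add atoms: iodine, II
Why: Pyridine-mediated α-iodination of an enone (conjugate addition of pyridine, iodination of the enolate, loss of pyridine); the only vinylic α-position is the future C10.

Step 2
Reactants: 2 (2-iodo-4,4-dimethylcyclohex-2-en-1-one); 3 ((3-ethoxy-3-oxopropyl)zinc bromide, THF solution)
Product: 4 ethyl 3-(3,3-dimethyl-6-oxocyclohex-1-en-1-yl)propanoate
Conditions: PdCl2(dppf) (5 mol%), THF, 25 → 45 °C
Reagents that add atoms: (3-ethoxy-3-oxopropyl)zinc bromide (3), CCOC(=O)CC[Zn]Br
Why: Negishi cross-coupling of the vinyl iodide with the zinc homoenolate under zerovalent palladium; the chelating diphosphine favours reductive elimination over β-hydride loss, and the ester is inert to the organozinc.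

Step 3
Reactants: 4 (ethyl 3-(3,3-dimethyl-6-oxocyclohex-1-en-1-yl)propanoate); 5 (acetylene)
Product: 6 ethyl 3-[(1R,6R)-5,5-dimethyl-2-oxobicyclo[4.2.0]oct-7-en-1-yl]propanoate (cis-fused cyclobutene; C10 and C5 as in 25)
Conditions: hν (λ = 366 nm), oxazaborolidine from (S)-α,α-bis(3,5-dimethylphenyl)prolinol and 2,4,6-trifluorophenylboronic acid activated with AlBr3 (50 mol%), 5 (saturated, slow stream), CH2Cl2, −75 °C, 4 at about 20 mM
Reagents that add atoms: acetylene (5), C#C
Why: Proposed new method: enone–alkyne [2+2] photocycloaddition to cyclobutenes is established without a catalyst, and AlBr3-activated oxazaborolidines are established for enantioselective enone–alkene [2+2] reactions, which is the closest known reaction type; their use with an alkyne partner on a 2-alkyl enone has not been shown. The Lewis acid should bind the C1 carbonyl of 4 (more basic than the ester), shift its absorption so that the complex is excited selectively at 366 nm, and shield one face of C10=C5. The excited complex should add to 5 to give a 1,4-biradical, and after spin inversion radical recombination closes the four-membered ring, so C10–C20 and C5–C6 form on the same enone face. C10 and C5 are set together: their absolute sense by the catalyst-shielded face, their cis relation by strain, since a trans-fused cyclobutene on a six-membered ring is prohibitively strained and the quaternary C10 could not epimerise afterwards. Regiochemistry is immaterial because 5 is symmetric and both of its carbons later become CH2O groups. The step needs chemoselectivity over the lumiketone rearrangement and enone dimerisation, which a large excess of 5, low temperature and low enone concentration should secure. It also needs face selectivity, which rests on the catalyst alone because 4 has no stereocentre.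

Step 4
Reactants: 6 (cyclobutene keto ester)
Product: 8 ethyl 3-[1,2-bis(hydroxymethyl)-3,3-dimethyl-6-oxocyclohexyl]propanoate with the two hydroxymethyl groups cis (C5 and C10 as in 25), via keto dialdehyde 7 (not isolated)
Conditions: O3, CH2Cl2/MeOH (3:1), −78 °C; then NaBH4 (3 equiv), −78 → −50 °C; aq. NH4Cl
Reagents that add atoms: ozone, [O-][O+]=O
Why: Ozonolysis cleaves the strained C6=C20 bond, and NaBH4 at low temperature reduces the aldehydes as they are released, much faster than the C1 ketone shielded by the quaternary C10 (aldehyde-selective borohydride reduction). Immediate reduction also prevents epimerisation of C5 through the C6 aldehyde, so the cis relation from step 3 is kept.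

Step 5
Reactants: 8 (keto diol ester)
Product: 9 11-(hydroxymethyl)-10,10-dimethyl-2-oxaspiro[5.5]undecane-3,7-dione with the lactone CH2O (C20) cis to the CH2OH (C6); C5 and C10 as in 25
Conditions: pyridinium p-toluenesulfonate (10 mol%), PhMe, 60 °C, ethanol removed
Reagents that add atoms: none
Why: Acid-catalysed lactonisation; only the C20 hydroxyl reaches C7 through a six-membered ring (the C6 hydroxyl would need an eight-membered one), and the quaternary C10 favours closure. Any hemiketal between the C6 hydroxyl and C1 is reversible and is drained in step 6.

Step 6
Reactants: 9 (hydroxy keto lactone)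
Product: 10 11-[(tert-butyldiphenylsilyl)oxymethyl]-10,10-dimethyl-2-oxaspiro[5.5]undecane-3,7-dione (stereocentres as in 9)
Conditions: t-BuPh2SiCl (1.2 equiv), imidazole (2.5 equiv), DMF, 25 °C
Reagents that add atoms: tert-butyl(chloro)diphenylsilane, CC(C)(C)[Si](Cl)(c1ccccc1)c1ccccc1
Why: Silylation of the primary alcohol with the most acid-tolerant common silyl group, chosen to survive steps 10 and 13 and to add bulk on the C5 side of the spiro centre.

Step 7
Reactants: 10 (silyl ether keto lactone)
Product: 11 11-[(tert-butyldiphenylsilyl)oxymethyl]-10,10-dimethyl-2-oxaspiro[5.5]undec-8-ene-3,7-dione (ring A enone C1(=O)–C2=C3; stereocentres as in 9)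
Conditions: 2-iodoxybenzoic acid (IBX, 2.5 equiv), DMSO/PhMe, 75 °C
Reagents that add atoms: none
Why: IBX dehydrogenation of a ketone to the enone; C1 can enolise only toward C2 because C10 is quaternary, and the lactone is inert. The enone is already that of 25, can no longer be deprotonated (C4 and C10 are quaternary) and keeps C1 flat for step 10.

Step 8
Reactants: 11 (enone lactone)
Product: 12 4-acetyl derivative of 11 (acetyl on C8; C8 epimers and enol form, configurationally labile; other centres as in 9)
Conditions: LiN(i-Pr)2 (1.15 equiv), THF, −78 °C; N-methoxy-N-methylacetamide (1.3 equiv), −78 → −20 °C; aq. NH4Cl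
Reagents that add atoms: N-methoxy-N-methylacetamide, CC(=O)N(C)OC
Why: Claisen-type C-acylation of the lactone enolate with a Weinreb amide, whose chelated adduct persists until quench and prevents O-acylation and double acylation. C8–H is the only acidic C–H in 11, and the neopentyl C3 of the enone should not undergo transannular Michael addition at this temperature; the C8 configuration is irrelevant because C8 becomes trigonal in step 9.

Step 9
Reactants: 12 (8-acetyl lactone)
Product: 15 4-acetyl-11-[(tert-butyldiphenylsilyl)oxymethyl]-10,10-dimethyl-2-oxaspiro[5.5]undeca-4,8-diene-3,7-dione (C8=C9 alkene bearing the acetyl group on C8; C5 and C10 as in 25), via selenide 13 (not isolated), via selenoxide 14 (not isolated)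
Conditions: PhSeCl (1.2 equiv), pyridine (1.5 equiv), CH2Cl2, 0 °C; then 30% aq. H2O2, 0 → 25 °C
Reagents that add atoms: none
Why: Selenenylation of the enolised β-keto lactone at C8, oxidation, and selenoxide syn-elimination toward C9, the only carbon with β-hydrogens. The doubly activated alkene cannot deconjugate because C10 is quaternary.

Step 10
Reactants: 15 (acetyl alkylidene lactone); 16 (buta-1,3-diene)
Product: 17 Diels–Alder adduct: 8-acetyl spirolactone with ring C closed as a cyclohexene (C12=C13); lactone and ring C cis-fused (H9 cis to the acetyl group) and C11 on the C1 side of C10; C5, C8, C9 and C10 as in 25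
Conditions: 16 (10 equiv), ZnCl2 (1.2 equiv), CH2Cl2/Et2O, 0 → 25 °C, sealed vessel
Reagents that add atoms: buta-1,3-diene (16), C=CC=C
Why: Lewis-acid-promoted Diels–Alder reaction of a ZnCl2-chelated 2-acyl α,β-unsaturated lactone; doubly activated dienophiles of this kind accept dienes even at a β-carbon next to a quaternary centre. Addition is suprafacial, so H9 and the acetyl group end up cis. The diene should approach C9 past the flat C1 carbonyl and not past C5 with its silyloxymethyl arm and the C4 methyls, which places C11 next to C1 and sets C9 and C8 together as in 25.

Step 11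
Reactants: 17 (Diels–Alder adduct)
Product: 19 α-diazoketone: the acetyl group of 17 converted into C15(=O)–C16H=N2 (other centres unchanged), via trifluoroacetyl ketone 18 (not isolated)
Conditions: LiN(SiMe3)2 (1.1 equiv), THF, −78 °C; CF3CO2CH2CF3 (1.3 equiv); then MeSO2N3 (1.5 equiv), Et3N, H2O (1 equiv), MeCN, 25 °C
Reagents that add atoms: methanesulfonyl azide, CS(=O)(=O)N=[N+]=[N-]
Why: Detrifluoroacetylative (Regitz-type) diazo transfer; the acetyl methyl group (C16) is the only enolisable position, Claisen condensation with the trifluoroacetate activates it, and the sulfonyl azide transfers N2 with loss of the trifluoroacetyl group.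

Step 12
Reactants: 19 (diazoketone)
Product: 20 cyclopropyl ketone: C16 bonded to C12 and C13 (tricyclo[3.2.1.0]octan-15-one unit fused to the lactone; C8, C9 and C13 as in 25)
Conditions: Rh2(OAc)4 (1 mol%), CH2Cl2, 25 °C, slow addition of 19
Reagents that add atoms: none
Why: Intramolecular cyclopropanation of the ring C alkene by the rhodium carbenoid, a known reaction of 1-diazoacetylcyclohex-3-enes. The tether allows addition only on the face of C12=C13 that carries C15, which fixes C13, and the remote electron-poor ring A alkene is not attacked.

Step 13
Reactants: 20 (cyclopropyl ketone)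
Product: 21 12-bromo ketone: bicyclo[3.2.1]octan-15-one with bromine at C12 on the face of ring C remote from the C15–C16 bridge (C8, C9 and C13 as in 25)
Conditions: HBr (33% in AcOH, 3 equiv), CH2Cl2, 0 °C, short contact; aq. NaHCO3
Reagents that add atoms: hydrogen bromide, Br
Why: Homoconjugate addition of HBr to the protonated cyclopropyl ketone. The C16–C12 bond lies outside the five-membered ring and nearly parallel to the carbonyl π-system, while C16–C13 lies near the carbonyl plane, so C16–C12 should break with bromide entering at C12 with inversion, giving the bicyclo[3.2.1] and not the bicyclo[2.2.2] skeleton; no reducing metal is used, so the ring A enone is kept.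

Step 14
Reactants: 21 (bromo ketone)
Product: 22 15-ketone with C16H2 and C12H2 (rings C and D complete; C8, C9 and C13 as in 25)
Conditions: Bu3SnH (1.3 equiv), AIBN (0.1 equiv), PhH, 80 °C
Reagents that add atoms: none
Why: Radical chain dehalogenation of a secondary bromide; bromine abstraction is much faster than stannyl addition to the hindered enone, and the C12 radical has no alkene within reach.

Step 15
Reactants: 22 (C15 ketone)
Product: 23 16-methyl 15-ketone (C16 epimers with methyl mainly exo; other centres as in 25)
Conditions: LiN(i-Pr)2 (1.1 equiv), THF, −78 °C; MeI (3 equiv), −78 → −30 °C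
Reagents that add atoms: iodomethane, CI
Why: Alkylation of a ketone enolate; C16 is the only enolisable position in 22 (C8 and C10 are quaternary, ring A has no acidic C–H). The C16 configuration is irrelevant because it is planarised again in step 16.

Step 16
Reactants: 23 (16-methyl ketone)
Product: 24 tert-butyldiphenylsilyl ether of 25 (16-hydroxyl exo toward C14 and 16-methyl endo)
Conditions: KN(SiMe3)2 (1.3 equiv), THF, −78 → −40 °C; 2-(benzenesulfonyl)-3-phenyloxaziridine (1.5 equiv), −78 °C; AcOH quench at −78 °C
Reagents that add atoms: 2-(benzenesulfonyl)-3-phenyloxaziridine, O=S(=O)(N1OC1c1ccccc1)c1ccccc1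
Why: Enolate hydroxylation with an N-sulfonyloxaziridine; the reagent should attack the tetrasubstituted C15=C16 enolate from the exo face next to the C14 bridge, because the endo face is screened by the C11–C12 bridge of the ring C chair. This puts the hydroxyl exo and the methyl endo as in 25; low temperature and an acidic quench guard against acyloin shift of the ketol.

Step 17
Reactants: 24 (silyl ether)
Product: 25 target CNP0530135.1 (6,16-dihydroxy-1,15-dioxo-6,7-secokaur-2-en-7,20-olide skeleton with configuration as in the SMILES)
Conditions: HF·pyridine, THF/pyridine, 0 → 25 °C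
Reagents that add atoms: none
Why: Fluoride-mediated cleavage of the silyl ether under buffered conditions that should not open the lactone or rearrange the ketol.

## Compound list

1 | 4,4-dimethylcyclohex-2-en-1-one | CC1(C)CCC(=O)C=C1 | starting material
2 | 2-iodo-4,4-dimethylcyclohex-2-en-1-one | CC1(C)CCC(=O)C(I)=C1 | intermediate
3 | (3-ethoxy-3-oxopropyl)zinc bromide | CCOC(=O)CC[Zn]Br | starting material
4 | ethyl 3-(3,3-dimethyl-6-oxocyclohex-1-en-1-yl)propanoate | CC1(C)CCC(=O)C(CCC(=O)OCC)=C1 | intermediate
5 | acetylene | C#C | starting material
6 | ethyl 3-[(1R,6R)-5,5-dimethyl-2-oxobicyclo[4.2.0]oct-7-en-1-yl]propanoate | CC1(C)CCC(=O)[C@]2(CCC(=O)OCC)C=C[C@H]12 | intermediate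
7 | keto dialdehyde, cis formyl groups at C10 and C5 (not isolated) | CC1(C)CCC(=O)[C@@](C=O)(CCC(=O)OCC)[C@@H]1C=O | intermediate
8 | keto diol ester, cis hydroxymethyl groups at C10 and C5 | CC1(C)CCC(=O)[C@@](CO)(CCC(=O)OCC)[C@@H]1CO | intermediate
9 | 11-(hydroxymethyl)-10,10-dimethyl-2-oxaspiro[5.5]undecane-3,7-dione (hydroxy keto spirolactone) | CC1(C)CCC(=O)[C@]2(COC(=O)CC2)[C@@H]1CO | intermediate
10 | tert-butyldiphenylsilyl ether of 9 | CC1(C)CCC(=O)[C@]2(COC(=O)CC2)[C@@H]1CO[Si](c3ccccc3)(c4ccccc4)C(C)(C)C | intermediate
11 | ring A enone spirolactone | CC1(C)C=CC(=O)[C@]2(COC(=O)CC2)[C@@H]1CO[Si](c3ccccc3)(c4ccccc4)C(C)(C)C | intermediate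
12 | 8-acetyl spirolactone (C8 epimers) | CC1(C)C=CC(=O)[C@]2(COC(=O)C(C(C)=O)C2)[C@@H]1CO[Si](c3ccccc3)(c4ccccc4)C(C)(C)C | intermediate
13 | 8-acetyl-8-(phenylselanyl) lactone (not isolated) | CC1(C)C=CC(=O)[C@]2(COC(=O)C(C(C)=O)([Se]c3ccccc3)C2)[C@@H]1CO[Si](c4ccccc4)(c5ccccc5)C(C)(C)C | intermediate
14 | selenoxide of 13 (not isolated) | CC1(C)C=CC(=O)[C@]2(COC(=O)C(C(C)=O)([Se](=O)c3ccccc3)C2)[C@@H]1CO[Si](c4ccccc4)(c5ccccc5)C(C)(C)C | intermediate
15 | 8-acetyl C8=C9 unsaturated spirolactone (dienophile) | CC1(C)C=CC(=O)[C@]2(COC(=O)C(C(C)=O)=C2)[C@@H]1CO[Si](c3ccccc3)(c4ccccc4)C(C)(C)C | intermediate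
16 | buta-1,3-diene | C=CC=C | starting material
17 | Diels–Alder adduct (ring C cyclohexene, 8-acetyl, cis-fused) | CC1(C)C=CC(=O)[C@]2(COC(=O)[C@@]3(C(C)=O)CC=CC[C@H]32)[C@@H]1CO[Si](c4ccccc4)(c5ccccc5)C(C)(C)C | intermediate
18 | trifluoroacetylated methyl ketone (not isolated) | CC1(C)C=CC(=O)[C@]2(COC(=O)[C@@]3(C(=O)CC(=O)C(F)(F)F)CC=CC[C@H]32)[C@@H]1CO[Si](c4ccccc4)(c5ccccc5)C(C)(C)C | intermediate
19 | α-diazoketone | CC1(C)C=CC(=O)[C@]2(COC(=O)[C@@]3(C(=O)C=[N+]=[N-])CC=CC[C@H]32)[C@@H]1CO[Si](c4ccccc4)(c5ccccc5)C(C)(C)C | intermediate
20 | cyclopropyl ketone (C16 bonded to C12 and C13) | CC1(C)C=CC(=O)[C@]2(COC(=O)[C@@]34C[C@@H]([C@H]5C[C@H]32)[C@@H]5C4=O)[C@@H]1CO[Si](c6ccccc6)(c7ccccc7)C(C)(C)C | intermediate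
21 | 12-bromo bicyclo[3.2.1]octan-15-one | CC1(C)C=CC(=O)[C@]2(COC(=O)[C@@]34C[C@@H]([C@@H](Br)C[C@H]32)CC4=O)[C@@H]1CO[Si](c5ccccc5)(c6ccccc6)C(C)(C)C | intermediate
22 | 15-ketone with C16H2 | CC1(C)C=CC(=O)[C@]2(COC(=O)[C@@]34C[C@@H](CC[C@H]32)CC4=O)[C@@H]1CO[Si](c5ccccc5)(c6ccccc6)C(C)(C)C | intermediate
23 | 16-methyl 15-ketone (C16 epimers) | CC1(C)C=CC(=O)[C@]2(COC(=O)[C@@]34C[C@@H](CC[C@H]32)C(C)C4=O)[C@@H]1CO[Si](c5ccccc5)(c6ccccc6)C(C)(C)C | intermediate
24 | tert-butyldiphenylsilyl ether of 25 | CC1(C)C=CC(=O)[C@]2(COC(=O)[C@@]34C[C@@H](CC[C@H]32)[C@](C)(O)C4=O)[C@@H]1CO[Si](c5ccccc5)(c6ccccc6)C(C)(C)C | intermediate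
25 | CNP0530135.1 | CC1(C)C=CC(=O)[C@]2(COC(=O)[C@@]34C[C@@H](CC[C@H]32)[C@](C)(O)C4=O)[C@@H]1CO | target

## Step count and least certain steps

Total: 17 steps. Longest linear sequence: 17 steps from 1 (3, 5 and 16 are purchased).

**Step 3 (key step, proposed new method).** Face selectivity or catalyst turnover may fail. The α-carbon of 4 carries no hydrogen, so the usual two-point binding of an enone to the oxazaborolidine is not available; the ester is a second Lewis-basic site; AlBr3 may engage the alkyne; and the lumiketone rearrangement takes over if bimolecular trapping is slow. Fallback with known chemistry: uncatalysed irradiation of 4 with excess 5 (about 350 nm, CH2Cl2, −78 °C) gives 6 together with its enantiomer F1. The mixture is ketalised with (2R,3R)-butane-2,3-diol (TsOH, benzene, water removal) to the diastereomeric dioxolanes, the ketal of 6 F2 and the ketal of the enantiomer F3. These are separated by chromatography or crystallisation, and aqueous acid returns 6 from F2, where the route is rejoined.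

**Step 10.** Cycloaddition at the neopentyl C9 may be too slow, and forcing it would erode face selectivity and polymerise 16 on the Lewis acid. Fallback from 15: the more electron-rich 2-(trimethylsilyloxy)buta-1,3-diene should add thermally (PhMe, 25–60 °C, no Lewis acid) with para orientation, its CH2 terminus next to the silyloxy carbon bonding to C9, to give the C12 silyl enol ether F7. CsF with PhNTf2 converts it into the C12 enol triflate F8 without moving the double bond, and Pd(OAc)2/PPh3 with HCO2H/Bu3N reduces the triflate to the C12=C13 alkene, rejoining at 17.

**Step 13.** Cleavage of the other cyclopropane bond (C16–C13, leading to a bicyclo[2.2.2]octane), loss of the silyl ether or elimination toward a ring C alkene may occur, because the opening is run in strong acid. Fallback from 20: hydrogenation (H2, Pd/C, EtOAc) saturates the ring A alkene to the cyclopropyl diketone F9. SmI2 (divalent samarium; THF, DMPU, t-BuOH, −78 °C) opens the cyclopropyl ketone by single-electron transfer under the same overlap control to give the diketone F10. IBX then restores the ring A enone; the C15 ketone cannot be dehydrogenated because C13 is a bridgehead. The route is rejoined at 22.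

**Step 4.** Over-reduction of the C1 ketone would let the C1 hydroxyl compete with the C20 hydroxyl for C7 in step 5, and the β-hydroxy ketone can lose C20 by retro-aldol cleavage under basic borohydride conditions. Fallback from 6: the C1 ketone is protected first as its dioxolane F4 (Me3SiOCH2CH2OSiMe3, cat. Me3SiOTf, CH2Cl2, −78 → −20 °C). Ozonolysis with exhaustive NaBH4 reduction gives the ketal diol F5, lactonisation gives the ketal lactone F6, and aqueous acid removes the dioxolane, rejoining at 9.

**Step 16.** Enolisation of the hindered tertiary C16–H may be slow, the ketol may undergo acyloin shift under base, or oxygen may be delivered to the endo face. Fallback from 22 under non-basic conditions: α-methylenation with paraformaldehyde and diisopropylammonium trifluoroacetate (THF, 65 °C) gives the 16-methylene 15-ketone F11. Mukaiyama-type hydration with Mn(dpm)3 (tris(dipivaloylmethanato)manganese, catalytic), PhSiH3 and O2, followed by P(OEt)3, should deliver a hydrogen atom to C17 and oxygen to the exo face of the C16 radical; the terminal enone should react far faster than the hindered ring A enone. The route is rejoined at 24.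

## Further compounds

F1 | step 3 | enantiomer of 6 | CC1(C)CCC(=O)[C@@]2(CCC(=O)OCC)C=C[C@@H]12
F2 | step 3 | (4R,5R)-4,5-dimethyl-1,3-dioxolane ketal of 6 | CC1(C)CCC2(O[C@H](C)[C@@H](C)O2)[C@]3(CCC(=O)OCC)C=C[C@H]13
F3 | step 3 | (4R,5R)-4,5-dimethyl-1,3-dioxolane ketal of F1 | CC1(C)CCC2(O[C@H](C)[C@@H](C)O2)[C@@]3(CCC(=O)OCC)C=C[C@@H]13
F4 | step 4 | 1,3-dioxolane ketal of 6 at C1 | CC1(C)CCC2(OCCO2)[C@]3(CCC(=O)OCC)C=C[C@H]13
F5 | step 4 | ketal diol ester (C1 dioxolane analogue of 8) | CC1(C)CCC2(OCCO2)[C@@](CO)(CCC(=O)OCC)[C@@H]1CO
F6 | step 4 | ketal hydroxy spirolactone (C1 dioxolane analogue of 9) | CC1(C)CCC2(OCCO2)[C@]3(COC(=O)CC3)[C@@H]1CO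
F7 | step 10 | cycloadduct with C12 trimethylsilyl enol ether (C12=C13) | CC1(C)C=CC(=O)[C@]2(COC(=O)[C@@]3(C(C)=O)CC=C(O[Si](C)(C)C)C[C@H]32)[C@@H]1CO[Si](c4ccccc4)(c5ccccc5)C(C)(C)C
F8 | step 10 | C12 enol triflate | CC1(C)C=CC(=O)[C@]2(COC(=O)[C@@]3(C(C)=O)CC=C(OS(=O)(=O)C(F)(F)F)C[C@H]32)[C@@H]1CO[Si](c4ccccc4)(c5ccccc5)C(C)(C)C
F9 | step 13 | cyclopropyl ketone with saturated ring A | CC1(C)CCC(=O)[C@]2(COC(=O)[C@@]34C[C@@H]([C@H]5C[C@H]32)[C@@H]5C4=O)[C@@H]1CO[Si](c6ccccc6)(c7ccccc7)C(C)(C)C
F10 | step 13 | ring-opened 1,15-diketone with saturated ring A | CC1(C)CCC(=O)[C@]2(COC(=O)[C@@]34C[C@@H](CC[C@H]32)CC4=O)[C@@H]1CO[Si](c5ccccc5)(c6ccccc6)C(C)(C)C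
F11 | step 16 | 16-methylene 15-ketone | CC1(C)C=CC(=O)[C@]2(COC(=O)[C@@]34C[C@@H](CC[C@H]32)C(=C)C4=O)[C@@H]1CO[Si](c5ccccc5)(c6ccccc6)C(C)(C)C
A1 | alternative 1 | bis-silylated spiro δ-lactone on ring A | CC1(C)CC[C@H](O[Si](C)(C)C(C)(C)C)[C@]2(COC(=O)CC2)[C@@H]1CO[Si](C)(C)C(C)(C)C
A2 | alternative 2 | ring A cyclohexene acid with quaternary C10 | CC1(C)CC=C[C@@](COCc2ccc(OC)cc2)(CCCO[Si](C)(C)C(C)(C)C)[C@@H]1C(O)=O
A3 | alternative 3 | lactone-fused bicyclo[3.2.1]oct-6-en-3-one | CC1(C)CC=C[C@]2(COC(=O)[C@@]34C[C@@H](CC(=O)[C@H]32)C(C)=C4)[C@@H]1CO[Si](C)(C)C(C)(C)C
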